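The data stem from a simulated flask from invented constants; noise was put on by code.

Counting partner is the easy step: one tris adduct holds one substrate and 3 coupling partner, and this flask has 1.05 partner per substrate.

- autumn: substrate 1.6 M; coupling partner 1.68 M; the very flask that is asked about, followed so far
- flask: substrate 1.6 M; coupling partner 1.68 M; time 2.5 h

autumn run (percent of the substrate charged)

| time / min | substrate / % | tris adduct / % | bis adduct / % |
|---|---|---|---|
| 6.00 | 3.1 | 13.5 | 1.5 |
| 12.0 | 1.2 | 18.3 | 0 |
| 20.0 | 0.5 | 19.2 | 0 |
| 25.0 | 0.1 | 18.7 | 0 |
| 30.0 | 0.4 | 19.9 | 0 |

(standard deviation of a reading: 0.5 percentage points)

- a species is counted by the substrate in it: one self-condensation product counts as two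
- amounts and yields of by-product count crystals too
- given per volume of solution although it is solid: crystals
- steps thought possible: coupling partner + mono adduct -> bis adduct + by-product; bis adduct + by-product -> side product; substrate + coupling partner -> mono adduct + by-product; 2 substrate -> self-condensation product; coupling partner + bis adduct -> tris adduct + by-product; crystals <-> by-product
- the reaction counts as stopped when no species that holds the substrate changes by six tenths of a point or more over the second half of the time

1. which holds at 2.5 h: what has brought the reaction to rest, or that it has not come to rest (all of the substrate has reacted / the coupling partner has run out first / it is still moving)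
2. share of the substrate used up at 2.5 h
3. tris adduct at 2.5 h, in percent of the substrate charged

One chemist stops at that count. The charges leave room for 35.0% tris adduct, so in her view the partner runs out first and tris adduct climbs until then.

The other chemist reads the autumn run, which is this same flask followed so far. Substrate reads 0.4% at 30.0 min, and tris adduct averages 19.3% over the last 3 readings, flat within the scatter. That much tris adduct has taken 55.0% of the partner. The remaining substrate must stand elsewhere, and two substrate can join without any partner.

So he carries one number, the split: substrate outside tris adduct per substrate in tris adduct, here 4.19, a selectivity factor averaged over the run. The self-condensation step goes with c(substrate) squared, the coupling step with c(substrate) times c(partner). Their ratio therefore moves with c(substrate)/c(partner), and as a rough rule the split should too. My own reckoning sides with him: tris adduct stays near 19.3% at 2.5 h, with substrate gone and partner left.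

The forecast says all of the substrate has reacted, with 99.9% used up and 19.5% tris adduct, on the ground that “the substrate has gone, and with it the feed for the chain”.

The flask gives 19.9% tris adduct and 100% used up: all of the substrate has reacted. At 2.50 h this flask has less substrate left than partner, 0% against 39% of its charge. Counted from the flask, self-condensation product and side product over tris adduct make a split of 4.04; the readings gave 4.19. Her count stands as a ceiling: the 35.0% tris adduct that the charges allow lies above the 19.9% of this flask.

    coupling partner + mono adduct → bis adduct + by-product (k = 0.00650 L mol⁻¹ s⁻¹)
    bis adduct + by-product → side product (k = 0.00350 L mol⁻¹ s⁻¹)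
    substrate + coupling partner → mono adduct + by-product (k = 0.00300 L mol⁻¹ s⁻¹)
    2 substrate → self-condensation product (k = 0.0150 L mol⁻¹ s⁻¹)
    coupling partner + bis adduct → tris adduct + by-product (k = 0.0170 L mol⁻¹ s⁻¹)
    crystals ⇌ by-product, rate k6*(cs6 - [by-product]) while solid is left; crystals form when [by-product] > cs6 (solubility = 0.650 M, k = 1.70 s⁻¹)

Take a second flask charged with 0.64 M substrate, partner held. The rough rule puts the split there at 1.68, which gives 37.4% tris adduct. The computed flask holds 36.2%, with 57% of its partner left.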